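Everything rests on cutting ring A at C4a–C5. The key step exploits that C5–C6–C7 of the phloroglucinol ring A form a malonyl unit, whereas O1, C8a, C8, C4a and the C3 oxygen already sit in a kojic-acid-derived 3-oxygenated 4-pyranone (ring C) carrying the B-ring aryl at C2. The precursor is therefore a tert-butyl 3-oxobutanoate whose C4 (future C8) bears this pyranone and the lavandulyl chain made from (S)-lavandulol. Heating should release tert-butanol and an acylketene whose ketene carbon acylates C4a, so ring A closes and aromatizes in one operation with the side chain fixed at C8 next to O1. Acidic loss of three MOM ethers finishes kushenol C.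

Key step: step 13

Remark: flavonol numbering is used for all ring atoms (kojic acid O1, C6, C5, C4, C3, C2 and CH2OH become flavonol O1, C2, C3, C4, C4a, C8a and C8). The lavandulyl carbon keeps one spatial arrangement from its creation to the target; its CIP letter is S at the acyl, alcohol, bromide and pyranyl-ethyl stages and R once C8 carries the keto ester or is aromatic, only because substituent priorities change.

Step 1
Reactants: 1 (S)-4-benzyloxazolidin-2-one; 2 3-methylbut-2-enoyl chloride
Product: 4 (4S)-4-benzyl-3-(3-methylbut-2-enoyl)oxazolidin-2-one, via N-lithio oxazolidinone 3 (not isolated)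
Conditions: n-BuLi, THF, −78 °C; then 2, −78 → 0 °C
Reagents that add atoms: none
Why: Standard loading of an Evans auxiliary by N-acylation of the lithiated oxazolidinone with an acid chloride; the 4S centre is bought with 1.

Step 2
Reactants: 4 (4S)-4-benzyl-3-(3-methylbut-2-enoyl)oxazolidin-2-one; 5 prenyl bromide (1-bromo-3-methylbut-2-ene)
Product: 7 (4S)-4-benzyl-3-[(2S)-5-methyl-2-(prop-1-en-2-yl)hex-4-enoyl]oxazolidin-2-one, via sodium Z-dienolate 6 (not isolated)
Conditions: NaN(SiMe3)2, THF, −78 °C; then 5, −78 → −40 °C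
Reagents that add atoms: none
Why: Deconjugative Evans alkylation, in which gamma-deprotonation gives the chelated Z-dienolate and the allylic bromide attacks its alpha carbon on the face away from the 4-benzyl group (the sense known for propionimide alkylation), which sets the lavandulyl carbon as 2S; the minor diastereomer should be removable by chromatography.

Step 3
Reactants: 7 (4S)-4-benzyl-3-[(2S)-5-methyl-2-(prop-1-en-2-yl)hex-4-enoyl]oxazolidin-2-one
Product: 8 (S)-lavandulol, (2S)-5-methyl-2-(prop-1-en-2-yl)hex-4-en-1-ol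
Conditions: LiBH4, MeOH (1 equiv), Et2O, 0 °C
Reagents that add atoms: none
Why: Reductive cleavage of the imide by borohydride should release the primary alcohol without epimerizing the alpha centre or touching either olefin, and returns the auxiliary.

Step 4
Reactants: 8 (S)-lavandulol
Product: 9 (S)-lavandulyl bromide, (2S)-1-bromo-5-methyl-2-(prop-1-en-2-yl)hex-4-ene
Conditions: CBr4, PPh3, CH2Cl2, 0 °C
Reagents that add atoms: carbon tetrabromide, BrC(Br)(Br)Br
Why: Appel bromination is an SN2 displacement at the CH2 group under neutral conditions, so no cation forms and neither homoallyl rearrangement nor change at the adjacent stereocentre is expected.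

Step 5
Reactants: 10 4-bromoresorcinol
Product: 11 1-bromo-2,4-bis(methoxymethoxy)benzene
Conditions: MOMCl, i-Pr2NEt, CH2Cl2, 0 °C → rt
Reagents that add atoms: chloromethyl methyl ether, COCCl
Why: Routine O-alkylation of both phenols with an alpha-chloro ether under amine base (Williamson-type acetal formation).

Step 6
Reactants: 11 1-bromo-2,4-bis(methoxymethoxy)benzene
Product: 12 2-[2,4-bis(methoxymethoxy)phenyl]-4,4,5,5-tetramethyl-1,3,2-dioxaborolane
Conditions: B2pin2, Pd(dppf)Cl2 (3 mol %), KOAc, 1,4-dioxane, 90 °C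
Reagents that add atoms: bis(pinacolato)diboron, CC1(C)OB(OC1(C)C)B1OC(C)(C)C(C)(C)O1
Why: Miyaura borylation of an aryl bromide; the MOM acetals are inert to palladium and acetate.

Step 7
Reactants: 13 kojic acid
Product: 14 2-bromo-3-hydroxy-6-(hydroxymethyl)-4H-pyran-4-one (6-bromokojic acid)
Conditions: NBS, DMF, 0 °C → rt
Reagents that add atoms: N-bromosuccinimide, O=C1CCC(=O)N1Br
Why: Electrophilic bromination at the ring carbon ortho to the enolic hydroxyl (future C2), the position at which kojic acid also undergoes Mannich reaction, hydroxymethylation and halogenation.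

Step 8
Reactants: 14 2-bromo-3-hydroxy-6-(hydroxymethyl)-4H-pyran-4-one
Product: 15 2-bromo-6-(hydroxymethyl)-3-(methoxymethoxy)-4H-pyran-4-one
Conditions: MOMCl (1.1 equiv), K2CO3, acetone, 0 °C → rt
Reagents that add atoms: chloromethyl methyl ether, COCCl
Why: Selective O-alkylation, since only the acidic enolic hydroxyl is deprotonated by carbonate while the neutral primary alcohol stays free.

Step 9
Reactants: 15 2-bromo-6-(hydroxymethyl)-3-(methoxymethoxy)-4H-pyran-4-one; 12 2-[2,4-bis(methoxymethoxy)phenyl]-4,4,5,5-tetramethyl-1,3,2-dioxaborolane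
Product: 16 2-[2,4-bis(methoxymethoxy)phenyl]-6-(hydroxymethyl)-3-(methoxymethoxy)-4H-pyran-4-one
Conditions: Pd(OAc)2 (5 mol %), SPhos (10 mol %), K3PO4, PhMe/H2O, 80 °C
Reagents that add atoms: none
Why: Suzuki–Miyaura coupling at the C2–Br bond, a vinylogous acyl bromide that should add readily to zerovalent palladium; the bulky biarylphosphine is chosen for the doubly ortho-substituted junction, and the free CH2OH is tolerated.

Step 10
Reactants: 16 2-[2,4-bis(methoxymethoxy)phenyl]-6-(hydroxymethyl)-3-(methoxymethoxy)-4H-pyran-4-one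
Product: 17 2-[2,4-bis(methoxymethoxy)phenyl]-6-(bromomethyl)-3-(methoxymethoxy)-4H-pyran-4-one
Conditions: CBr4, PPh3, 2,6-lutidine, CH2Cl2, 0 °C
Reagents that add atoms: carbon tetrabromide, BrC(Br)(Br)Br
Why: Appel bromination of a primary, benzylic-type alcohol under buffered neutral conditions that should leave the three MOM acetals intact.

Step 11
Reactants: 17 2-[2,4-bis(methoxymethoxy)phenyl]-6-(bromomethyl)-3-(methoxymethoxy)-4H-pyran-4-one; 9 (S)-lavandulyl bromide
Product: 19 2-[2,4-bis(methoxymethoxy)phenyl]-3-(methoxymethoxy)-6-[(3S)-6-methyl-3-(prop-1-en-2-yl)hept-5-en-1-yl]-4H-pyran-4-one, via (S)-lavandulylmagnesium bromide 18 (not isolated)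
Conditions: 9, Mg, THF, rt; then added slowly to 17, Li2CuCl4 (5 mol %), THF, −78 → −30 °C
Reagents that add atoms: none
Why: Copper-catalysed Kochi-type sp3–sp3 coupling of a primary alkyl Grignard reagent with an activated benzylic-type bromide, which at low temperature should outrun addition to the vinylogous-ester carbonyl; the stereocentre is beta to magnesium and is not involved.

Step 12
Reactants: 19 2-[2,4-bis(methoxymethoxy)phenyl]-3-(methoxymethoxy)-6-[(3S)-6-methyl-3-(prop-1-en-2-yl)hept-5-en-1-yl]-4H-pyran-4-one; 20 mono-tert-butyl malonate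
Product: 23 tert-butyl (6R)-4-{6-[2,4-bis(methoxymethoxy)phenyl]-5-(methoxymethoxy)-4-oxo-4H-pyran-2-yl}-9-methyl-3-oxo-6-(prop-1-en-2-yl)dec-8-enoate (both C4 epimers), via tert-butyl malonyl chloride 21 (not isolated), via C8 lithium dienolate 22 (not isolated)
Conditions: 20, 1-chloro-N,N,2-trimethylprop-1-en-1-amine, CH2Cl2, 0 °C; 19, LiN(SiMe3)2 (2.2 equiv), THF, −78 °C; then 21, −78 °C; AcOH quench
Reagents that add atoms: none
Why: Claisen-type C-acylation of a vinylogous lithium enolate (gamma-deprotonated 2-alkyl-4-pyranone) by a malonyl half-ester chloride, as practised with dioxinone dienolates, the second equivalent of base absorbing the proton of the more acidic product; the new C8 stereocentre is uncontrolled and irrelevant because step 13 destroys it.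

Step 13
Reactants: 23 tert-butyl (6R)-4-{6-[2,4-bis(methoxymethoxy)phenyl]-5-(methoxymethoxy)-4-oxo-4H-pyran-2-yl}-9-methyl-3-oxo-6-(prop-1-en-2-yl)dec-8-enoate
Product: 25 3,2',4'-tri-O-(methoxymethyl)kushenol C, via acylketene 24 (not isolated)
Conditions: PhMe (0.005 M), reflux (110 °C), N2 sweep to remove t-BuOH
Reagents that add atoms: none
Why: Proposed new method: near 110 °C the tert-butyl beta-keto ester should eliminate tert-butanol, the established thermal route from such esters to acylketenes, giving 24 in which the ketene carbon C5 lies within reach of C4a, the alpha carbon of the vinylogous ester O1–C8a=C4a–C4=O and the nucleophilic position of a 4-pyranone. Ring A (C4a, C5, C6, C7, C8, C8a) then closes at the new C4a–C5 bond either by attack of C4a on the sp ketene carbon (a six-membered exo closure onto C5=O) or, after enolization of C7 toward C8, by thermal six-electron electrocyclization of the dienylketene C4a=C8a–C8=C7–C6=C5=O, and two enolizations (hydrogen lost from C4a and C8) aromatize it to the 5,7-diol. The closest known reaction type is thermolytic acylketene generation from tert-butyl beta-keto esters or dioxinones with intramolecular C-acylation and aromatization to resorcylates, together with dienylketene electrocyclization in benzannulations; new here is the use of a 4-pyranone ring carbon as the carbon nucleophile. No stereocentre is formed: the C8 epimers of 23 converge when C8 becomes aromatic, and the lavandulyl carbon, insulated by a CH2 group and never enolizable, keeps its configuration. The step needs intramolecular C-acylation to beat ketene dimerization, re-addition of tert-butanol and loss of isobutene with decarboxylation, which high dilution, removal of tert-butanol in the gas stream, base-washed glassware and the six-membered geometry should secure, while regiochemistry is fixed because the O1–C8a bond stays intact and holds the side chain at C8, away from C6. Neutral heat should leave the MOM acetals and both olefins untouched.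

Step 14
Reactants: 25 3,2',4'-tri-O-(methoxymethyl)kushenol C
Product: 26 kushenol C
Conditions: HCl (1.25 M in MeOH), 0 °C → rt
Reagents that add atoms: none
Why: Acid-catalysed transacetalization of the three MOM acetals to methanol, kept cold and dilute so that the free 7-OH does not add to a protonated side-chain olefin (chroman formation).

Compound list
1 | (S)-4-benzyloxazolidin-2-one | O=C1N[C@@H](Cc2ccccc2)CO1 | starting material
2 | 3-methylbut-2-enoyl chloride | CC(C)=CC(=O)Cl | starting material
3 | N-lithio (S)-4-benzyloxazolidin-2-one | [Li]N1[C@@H](Cc2ccccc2)COC1=O | intermediate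
4 | (4S)-4-benzyl-3-(3-methylbut-2-enoyl)oxazolidin-2-one | CC(C)=CC(=O)N1[C@@H](Cc2ccccc2)COC1=O | intermediate
5 | prenyl bromide | CC(C)=CCBr | starting material
6 | sodium Z-dienolate of 4 | C=C(C)/C=C(\O[Na])N1[C@@H](Cc2ccccc2)COC1=O | intermediate
7 | (4S)-4-benzyl-3-[(2S)-5-methyl-2-(prop-1-en-2-yl)hex-4-enoyl]oxazolidin-2-one | C=C(C)[C@H](CC=C(C)C)C(=O)N1[C@@H](Cc2ccccc2)COC1=O | intermediate
8 | (S)-lavandulol | C=C(C)[C@H](CC=C(C)C)CO | intermediate
9 | (S)-lavandulyl bromide | C=C(C)[C@H](CC=C(C)C)CBr | intermediate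
10 | 4-bromoresorcinol | Oc1ccc(Br)c(O)c1 | starting material
11 | 1-bromo-2,4-bis(methoxymethoxy)benzene | COCOc1ccc(Br)c(OCOC)c1 | intermediate
12 | 2-[2,4-bis(methoxymethoxy)phenyl]-4,4,5,5-tetramethyl-1,3,2-dioxaborolane | COCOc1ccc(B2OC(C)(C)C(C)(C)O2)c(OCOC)c1 | intermediate
13 | kojic acid | O=c1cc(CO)occ1O | starting material
14 | 2-bromo-3-hydroxy-6-(hydroxymethyl)-4H-pyran-4-one | O=c1cc(CO)oc(Br)c1O | intermediate
15 | 2-bromo-6-(hydroxymethyl)-3-(methoxymethoxy)-4H-pyran-4-one | O=c1cc(CO)oc(Br)c1OCOC | intermediate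
16 | 2-[2,4-bis(methoxymethoxy)phenyl]-6-(hydroxymethyl)-3-(methoxymethoxy)-4H-pyran-4-one | O=c1cc(CO)oc(-c2ccc(OCOC)cc2OCOC)c1OCOC | intermediate
17 | 2-[2,4-bis(methoxymethoxy)phenyl]-6-(bromomethyl)-3-(methoxymethoxy)-4H-pyran-4-one | O=c1cc(CBr)oc(-c2ccc(OCOC)cc2OCOC)c1OCOC | intermediate
18 | (S)-lavandulylmagnesium bromide | C=C(C)[C@H](CC=C(C)C)C[Mg]Br | intermediate
19 | 2-[2,4-bis(methoxymethoxy)phenyl]-3-(methoxymethoxy)-6-[(3S)-6-methyl-3-(prop-1-en-2-yl)hept-5-en-1-yl]-4H-pyran-4-one | C=C(C)[C@H](CC=C(C)C)CCc1cc(=O)c(OCOC)c(-c2ccc(OCOC)cc2OCOC)o1 | intermediate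
20 | mono-tert-butyl malonate | CC(C)(C)OC(=O)CC(=O)O | starting material
21 | tert-butyl malonyl chloride (tert-butyl 3-chloro-3-oxopropanoate) | CC(C)(C)OC(=O)CC(=O)Cl | intermediate
22 | C8 lithium dienolate of 19 (4-lithiooxy-2-alkylidene-2H-pyran form) | C=C(C)[C@H](CC=C(C)C)CC=C1C=C(O[Li])C(OCOC)=C(c2ccc(OCOC)cc2OCOC)O1 | intermediate
23 | tert-butyl (6R)-4-{6-[2,4-bis(methoxymethoxy)phenyl]-5-(methoxymethoxy)-4-oxo-4H-pyran-2-yl}-9-methyl-3-oxo-6-(prop-1-en-2-yl)dec-8-enoate (both C4 epimers) | C=C(C)[C@H](CC=C(C)C)CC(C(=O)CC(=O)OC(C)(C)C)c1cc(=O)c(OCOC)c(-c2ccc(OCOC)cc2OCOC)o1 | intermediate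
24 | acylketene from 23 (C7(=O)–C6H=C5=O) | C=C(C)[C@H](CC=C(C)C)CC(C(=O)C=C=O)c1cc(=O)c(OCOC)c(-c2ccc(OCOC)cc2OCOC)o1 | intermediate
25 | 3,2',4'-tri-O-(methoxymethyl)kushenol C | C=C(C)[C@H](CC=C(C)C)Cc1c(O)cc(O)c2c(=O)c(OCOC)c(-c3ccc(OCOC)cc3OCOC)oc12 | intermediate
26 | kushenol C, 2-(2,4-dihydroxyphenyl)-3,5,7-trihydroxy-8-[(2R)-5-methyl-2-(prop-1-en-2-yl)hex-4-en-1-yl]-4H-chromen-4-one | C=C(C)[C@H](CC=C(C)C)Cc1c(O)cc(O)c2c(=O)c(O)c(-c3ccc(O)cc3O)oc12 | target

Total steps: 14. Longest linear sequence: 8 steps (13 → 26 through steps 7 to 14; equally 1 → 26 through steps 1 to 4 and 11 to 14).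

Steps most likely to fail

Step 13. The acylketene may dimerize, re-add tert-butanol, or the ester may lose isobutene and decarboxylate before the weakly nucleophilic C4a acylates. The fallback abandons the annulation for known late-stage cross-coupling; it sets out from Grignard reagent 18 (made from 9 as in step 11) and comes back to the route at 26. Purchased morin F1 is fully protected with NaH and MOMCl in DMF to give 3,5,7,2',4'-penta-O-(methoxymethyl)morin F2. Electrophilic iodination with NIS in DMF, which in 5,7-di-O-alkylated flavones is directed to C8, should give 8-iodo-penta-O-(methoxymethyl)morin F3. Transmetalation of 18 with ZnCl2 gives (S)-lavandulylzinc chloride F4, and Negishi coupling of F4 with F3 (Pd(OAc)2, SPhos, THF, 50 °C) should give penta-O-(methoxymethyl)kushenol C F5, which is deprotected under the conditions of step 14 to 26.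

Step 11. The organometallic may attack the pyranone ring or its carbonyl, halogen–metal exchange may cause homocoupling of the bromide, or slow homoallyl–cyclopropylcarbinyl equilibration of the Grignard reagent may erode enantiopurity. The fallback reverses the polarity so that C8 is a soft carbanion; it sets out from 17 and comes back at 19. Displacement of bromide with PhSO2Na in DMF should give 2-[2,4-bis(methoxymethoxy)phenyl]-3-(methoxymethoxy)-6-[(phenylsulfonyl)methyl]-4H-pyran-4-one F6. Its potassium salt (K2CO3, NaI cat., DMF, 50 °C) is alkylated with bromide 9 to the C8-lavandulyl sulfone F7 (both C8 epimers), and reductive desulfonylation with SmI2 in THF/MeOH at −78 °C returns 19.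

Step 12. Proton transfer from the acidic malonyl donor may quench the dienolate, or acylation may occur on oxygen or twice. The fallback separates carboxylation from chain extension; it sets out from 19 and comes back at 23. Dienolate 22 is quenched with CO2 to give 2-{6-[2,4-bis(methoxymethoxy)phenyl]-5-(methoxymethoxy)-4-oxo-4H-pyran-2-yl}-4-(prop-1-en-2-yl)-7-methyloct-6-enoic acid F8. Activation with CDI in THF gives the acyl imidazolide F9 (not isolated), which undergoes Masamune–Brooks decarboxylative Claisen extension with the magnesium salt of 20 (20, MgCl2, Et3N, THF, rt) to 23.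

Further compounds
F1 | step 13 | morin (purchased) | O=c1c(O)c(-c2ccc(O)cc2O)oc2cc(O)cc(O)c12
F2 | step 13 | 3,5,7,2',4'-penta-O-(methoxymethyl)morin | COCOc1ccc(-c2oc3cc(OCOC)cc(OCOC)c3c(=O)c2OCOC)c(OCOC)c1
F3 | step 13 | 8-iodo-penta-O-(methoxymethyl)morin | COCOc1ccc(-c2oc3c(I)c(OCOC)cc(OCOC)c3c(=O)c2OCOC)c(OCOC)c1
F4 | step 13 | (S)-lavandulylzinc chloride | C=C(C)[C@H](CC=C(C)C)C[Zn]Cl
F5 | step 13 | penta-O-(methoxymethyl)kushenol C | C=C(C)[C@H](CC=C(C)C)Cc1c(OCOC)cc(OCOC)c2c(=O)c(OCOC)c(-c3ccc(OCOC)cc3OCOC)oc12
F6 | step 11 | 2-[2,4-bis(methoxymethoxy)phenyl]-3-(methoxymethoxy)-6-[(phenylsulfonyl)methyl]-4H-pyran-4-one | O=c1cc(CS(=O)(=O)c2ccccc2)oc(-c2ccc(OCOC)cc2OCOC)c1OCOC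
F7 | step 11 | C8-lavandulyl sulfone (both C8 epimers) | C=C(C)[C@H](CC=C(C)C)CC(S(=O)(=O)c1ccccc1)c1cc(=O)c(OCOC)c(-c2ccc(OCOC)cc2OCOC)o1
F8 | step 12 | C8 carboxylic acid of 19 (both C8 epimers) | C=C(C)[C@H](CC=C(C)C)CC(C(=O)O)c1cc(=O)c(OCOC)c(-c2ccc(OCOC)cc2OCOC)o1
F9 | step 12 | acyl imidazolide of F8 | C=C(C)[C@H](CC=C(C)C)CC(C(=O)n1ccnc1)c1cc(=O)c(OCOC)c(-c2ccc(OCOC)cc2OCOC)o1
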